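**Strategy.** Ring C of the upper flavan unit is disconnected at the aryl ether O1–C8a and at C3–C4. This is a [3+3] annulation that exploits the 1,3-relationship across C4a of ring A between benzylic C4 (nucleophile) and fluorine-bearing C8a (electrophile). The partner is an enantiopure α-hydroxy dibenzyl acetal carrying O1–C2(aryl)–C3. Its magnesium alkoxide directs replacement of one acetal benzyloxy group by the benzylic Grignard carbon (C3–C4, setting C3), then displaces fluoride (O1–C8a) in the same flask to give penta-O-benzyl-epicatechin. DDQ activation of C4, Lewis-acid union with C8 of benzylated taxifolin (4β) and hydrogenolysis complete the synthesis.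

Key step: step 8

Remark: the target is read as epicatechin-(4β→8)-taxifolin, (2R,3R,4R) in the upper flavan and (2R,3R) in the lower dihydroflavonol; flavonoid numbering (O1, C2, C3, C4, C4a, C5–C8, C8a; rings A, C, B) is used for the upper unit, and ring D is the phloroglucinol ring of the taxifolin unit.

**Step 1**
Reactants: 1 1,3,5-trifluorobenzene
Product: 2 1,3-bis(benzyloxy)-5-fluorobenzene
Conditions: BnOH (2.1 equiv), NaH, NMP, 0 → 90 °C
Reagents that add atoms: benzyl alcohol, OCc1ccccc1
Why: Twofold SNAr, each exchange activated by the remaining meta fluorines; after two exchanges the ring should be too electron-rich for a third at this temperature.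

**Step 2**
Reactants: 2 1,3-bis(benzyloxy)-5-fluorobenzene
Product: 3 2,4-bis(benzyloxy)-6-fluorobenzaldehyde
Conditions: POCl3, DMF, 0 → 60 °C; then aq. NaOAc
Reagents that add atoms: N,N-dimethylformamide, CN(C)C=O; water, O
Why: Vilsmeier–Haack formylation should occur ortho/para to both benzyloxy groups at the position next to the small fluorine, which is less hindered than the position between the two benzyloxy groups.

**Step 3**
Reactants: 3 2,4-bis(benzyloxy)-6-fluorobenzaldehyde
Product: 4 [2,4-bis(benzyloxy)-6-fluorophenyl]methanol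
Conditions: NaBH4, THF/MeOH, 0 °C
Reagents that add atoms: none
Why: Borohydride reduction of an aryl aldehyde; no other reducible group is present.

**Step 4**
Reactants: 4 [2,4-bis(benzyloxy)-6-fluorophenyl]methanol
Product: 5 1,5-bis(benzyloxy)-2-(chloromethyl)-3-fluorobenzene
Conditions: SOCl2, Et3N, CH2Cl2, −20 → 0 °C; used at once as a cold solution
Reagents that add atoms: thionyl chloride, O=S(Cl)Cl
Why: Deoxychlorination via the chlorosulfite under amine buffering; the electron-rich chloride is not stored, to avoid self-alkylation.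

**Step 5**
Reactants: 6 1-[3,4-bis(benzyloxy)phenyl]ethan-1-one
Product: 7 2-[3,4-bis(benzyloxy)phenyl]-2-oxoacetaldehyde hydrate
Conditions: SeO2, dioxane/H2O, 100 °C
Reagents that add atoms: selenium dioxide, O=[Se]=O; water, O
Why: Riley oxidation of the aryl methyl ketone to the arylglyoxal, isolated as its hydrate.

**Step 6**
Reactants: 7 2-[3,4-bis(benzyloxy)phenyl]-2-oxoacetaldehyde hydrate
Product: 8 2,2-bis(benzyloxy)-1-[3,4-bis(benzyloxy)phenyl]ethan-1-one
Conditions: BnOH (2.5 equiv), TsOH·H2O (cat.), toluene, reflux, Dean–Stark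
Reagents that add atoms: benzyl alcohol, OCc1ccccc1
Why: Acid-catalysed acetalisation with azeotropic water removal; only the aldehyde-level carbon is electrophilic enough, the aryl ketone stays free.

**Step 7**
Reactants: 8 2,2-bis(benzyloxy)-1-[3,4-bis(benzyloxy)phenyl]ethan-1-one
Product: 9 (1R)-2,2-bis(benzyloxy)-1-[3,4-bis(benzyloxy)phenyl]ethan-1-ol
Conditions: RuCl(p-cymene)[(S,S)-TsDPEN] (1 mol%), HCO2H/Et3N (5:2), CH2Cl2, 30 °C
Reagents that add atoms: none
Why: Noyori asymmetric transfer hydrogenation; the (S,S)-catalyst should deliver hydride to the same face as in aryl methyl ketones, which here (acetal carbon outranks aryl) is the (R)-carbinol, the future C2.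

**Step 8**
Reactants: 5 1,5-bis(benzyloxy)-2-(chloromethyl)-3-fluorobenzene; 9 (1R)-2,2-bis(benzyloxy)-1-[3,4-bis(benzyloxy)phenyl]ethan-1-ol
Product: 13 (2R,3R)-3,5,7-tris(benzyloxy)-2-[3,4-bis(benzyloxy)phenyl]chromane (penta-O-benzyl-(−)-epicatechin), via benzylic Grignard reagent 10 (not isolated), via chloromagnesium alkoxide 11 (not isolated), via open-chain fluoroaryl alkoxide 12 (not isolated)
Conditions: 5 (2.5 equiv), Mg, LiCl, Et2O, 0 °C; 9, i-PrMgCl (1.0 equiv), toluene, 0 °C; combine, MgBr2·OEt2, toluene, 0 → 45 °C; then t-BuOK, DMF, 90 °C (one flask)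
Reagents that add atoms: none
Why: Proposed new method: the chloromagnesium alkoxide 11 chelates one of the two acetal oxygens in a five-membered ring, the chelated benzyloxy group leaves as a magnesium-bound ion pair and Grignard reagent 10 delivers its benzylic carbon to C3 anti to the departing oxygen (C3–C4), which leaves O3 as a benzyl ether and O1 as the only alkoxide; after the switch to potassium in DMF this alkoxide closes ring C by 6-exo addition–elimination (SNAr through a Meisenheimer adduct) at the fluorine-bearing C8a, which is meta to both benzyloxy groups and so not deactivated (O1–C8a). The closest known reaction types are the chelation-assisted cleavage of acetals by Grignard reagents next to a free hydroxyl group and the tandem SN2–SNAr chroman annulation of 2-fluorobenzyl nucleophiles; new is their merger on an acyclic α-oxido acetal with 1,2-induction. The new stereocenter C3 is controlled by the (R)-carbinol centre C2: the chelate that keeps the spectator benzyloxy group trans to the aryl group should be preferred, and invertive entry of carbon then gives the 2,3-syn (in the ring 2,3-cis) relationship, while C2 itself is not touched. Chemoselectivity between O1 and O3 is secured because O3 emerges from the C–C bond formation already benzylated, so only the six-membered closure is possible. The step needs substitution to outrun 1,2-hydride shift of the α-oxido oxocarbenium ion, which excess 10, MgBr2·OEt2 and a non-coordinating solvent should favour.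

**Step 9**
Reactants: 13 penta-O-benzyl-(−)-epicatechin
Product: 14 (2R,3R,4S)-3,5,7-tris(benzyloxy)-2-[3,4-bis(benzyloxy)phenyl]-4-(2-ethoxyethoxy)chromane (4β-ether, trans to the 3-benzyloxy group)
Conditions: DDQ (2 equiv), 2-ethoxyethanol (5 equiv), CH2Cl2, rt
Reagents that add atoms: 2-ethoxyethanol, CCOCCO
Why: DDQ benzylic C–H oxidation: hydride abstraction at C4 gives a cation stabilised by the ring A oxygens, which the alcohol should trap trans to the 3-benzyloxy group.

**Step 10**
Reactants: 15 (+)-taxifolin, (2R,3R)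
Product: 16 (2R,3R)-5,7-bis(benzyloxy)-2-[3,4-bis(benzyloxy)phenyl]-3-hydroxychroman-4-one (5,7,3',4'-tetra-O-benzyltaxifolin)
Conditions: BnBr (4.4 equiv), K2CO3, DMF, 0 °C → rt
Reagents that add atoms: benzyl bromide, BrCc1ccccc1
Why: Williamson etherification of the four phenols; K2CO3 does not deprotonate the aliphatic 3-OH, and mild temperature should keep C2 and C3 intact.

**Step 11**
Reactants: 14 4β-(2-ethoxyethoxy) ether of penta-O-benzyl-epicatechin; 16 5,7,3',4'-tetra-O-benzyltaxifolin (3 equiv)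
Product: 17 3,5,7,3',4'-penta-O-benzyl-(−)-epicatechin-(4β→8)-5,7,3',4'-tetra-O-benzyl-(+)-taxifolin
Conditions: TMSOTf (cat.), 4 Å MS, CH2Cl2, −78 → −40 °C
Reagents that add atoms: none
Why: Lewis-acid ionisation to the C4 benzylic cation and Friedel–Crafts alkylation by C8 of ring D (the standard procyanidin 4→8 coupling); attack anti to the 3-benzyloxy group should set C4 as 4β (3,4-trans).

**Step 12**
Reactants: 17 nona-O-benzyl dimer
Product: 18 epicatechin-(4β→8)-taxifolin (target)
Conditions: H2 (1 atm), Pd(OH)2/C, THF/MeOH/H2O, rt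
Reagents that add atoms: none
Why: Hydrogenolysis of nine benzyl ethers; the conjugated aryl ketone, the ring ethers and the interflavan bond should survive these mild conditions.

**Compound list**
1 | 1,3,5-trifluorobenzene | Fc1cc(F)cc(F)c1 | starting material
2 | 1,3-bis(benzyloxy)-5-fluorobenzene | Fc1cc(OCc2ccccc2)cc(OCc2ccccc2)c1 | intermediate
3 | 2,4-bis(benzyloxy)-6-fluorobenzaldehyde | O=Cc1c(F)cc(OCc2ccccc2)cc1OCc1ccccc1 | intermediate
4 | [2,4-bis(benzyloxy)-6-fluorophenyl]methanol | OCc1c(F)cc(OCc2ccccc2)cc1OCc1ccccc1 | intermediate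
5 | 1,5-bis(benzyloxy)-2-(chloromethyl)-3-fluorobenzene | ClCc1c(F)cc(OCc2ccccc2)cc1OCc1ccccc1 | intermediate
6 | 1-[3,4-bis(benzyloxy)phenyl]ethan-1-one | CC(=O)c1ccc(OCc2ccccc2)c(OCc2ccccc2)c1 | starting material
7 | 2-[3,4-bis(benzyloxy)phenyl]-2-oxoacetaldehyde hydrate | OC(O)C(=O)c1ccc(OCc2ccccc2)c(OCc2ccccc2)c1 | intermediate
8 | 2,2-bis(benzyloxy)-1-[3,4-bis(benzyloxy)phenyl]ethan-1-one | O=C(c1ccc(OCc2ccccc2)c(OCc2ccccc2)c1)C(OCc1ccccc1)OCc1ccccc1 | intermediate
9 | (1R)-2,2-bis(benzyloxy)-1-[3,4-bis(benzyloxy)phenyl]ethan-1-ol | O[C@H](c1ccc(OCc2ccccc2)c(OCc2ccccc2)c1)C(OCc1ccccc1)OCc1ccccc1 | intermediate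
10 | [2,4-bis(benzyloxy)-6-fluorobenzyl]magnesium chloride | Cl[Mg]Cc1c(F)cc(OCc2ccccc2)cc1OCc1ccccc1 | intermediate
11 | chloromagnesium alkoxide of 9 | Cl[Mg]O[C@H](c1ccc(OCc2ccccc2)c(OCc2ccccc2)c1)C(OCc1ccccc1)OCc1ccccc1 | intermediate
12 | chloromagnesium (1R,2R)-2-(benzyloxy)-3-[2,4-bis(benzyloxy)-6-fluorophenyl]-1-[3,4-bis(benzyloxy)phenyl]propan-1-olate | Cl[Mg]O[C@H](c1ccc(OCc2ccccc2)c(OCc2ccccc2)c1)[C@H](OCc1ccccc1)Cc1c(F)cc(OCc2ccccc2)cc1OCc1ccccc1 | intermediate
13 | (2R,3R)-3,5,7-tris(benzyloxy)-2-[3,4-bis(benzyloxy)phenyl]chromane (penta-O-benzyl-(−)-epicatechin) | C1c2c(OCc3ccccc3)cc(OCc3ccccc3)cc2O[C@H](c2ccc(OCc3ccccc3)c(OCc3ccccc3)c2)[C@@H]1OCc1ccccc1 | intermediate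
14 | (2R,3R,4S)-3,5,7-tris(benzyloxy)-2-[3,4-bis(benzyloxy)phenyl]-4-(2-ethoxyethoxy)chromane | CCOCCO[C@H]1c2c(OCc3ccccc3)cc(OCc3ccccc3)cc2O[C@H](c2ccc(OCc3ccccc3)c(OCc3ccccc3)c2)[C@@H]1OCc1ccccc1 | intermediate
15 | (+)-taxifolin, (2R,3R) | O=C1c2c(O)cc(O)cc2O[C@H](c2ccc(O)c(O)c2)[C@H]1O | starting material
16 | (2R,3R)-5,7-bis(benzyloxy)-2-[3,4-bis(benzyloxy)phenyl]-3-hydroxychroman-4-one | O=C1c2c(OCc3ccccc3)cc(OCc3ccccc3)cc2O[C@H](c2ccc(OCc3ccccc3)c(OCc3ccccc3)c2)[C@H]1O | intermediate
17 | 3,5,7,3',4'-penta-O-benzyl-(−)-epicatechin-(4β→8)-5,7,3',4'-tetra-O-benzyl-(+)-taxifolin | O=C1c2c(OCc3ccccc3)cc(OCc3ccccc3)c([C@H]3c4c(OCc5ccccc5)cc(OCc5ccccc5)cc4O[C@H](c4ccc(OCc5ccccc5)c(OCc5ccccc5)c4)[C@@H]3OCc3ccccc3)c2O[C@H](c2ccc(OCc3ccccc3)c(OCc3ccccc3)c2)[C@H]1O | intermediate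
18 | epicatechin-(4β→8)-taxifolin | O=C1c2c(O)cc(O)c([C@H]3c4c(O)cc(O)cc4O[C@H](c4ccc(O)c(O)c4)[C@@H]3O)c2O[C@H](c2ccc(O)c(O)c2)[C@H]1O | target

**Total step count:** 12. **Longest linear sequence:** 8 steps (1, 2, 3, 4, 8, 9, 11, 12).

**Steps most likely to fail**

1. Step 8 (Proposed new method). What may go wrong:
   - The α-oxido acetal may ionise and undergo a 1,2-hydride shift to the α-benzyloxy ketone, which 10 would then attack.
   - Carbon may enter through an open, Felkin-type oxocarbenium ion and give the 2,3-anti isomer.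
   - Fluoride displacement may be sluggish.

   Fallback (known chemistry, stepwise): it sets out from 9 and Grignard reagent 10 and comes back at 13.
   - O1 of 9 is protected (NaH, 4-methoxybenzyl chloride, DMF) to give the 4-methoxybenzyl ether acetal F1.
   - Mild acetal hydrolysis (aq. AcOH/THF) gives the α-alkoxy aldehyde F2.
   - Cram-chelate-controlled addition of 10 (MgBr2·OEt2, CH2Cl2, −78 °C) should give the syn alcohol F3.
   - O3 is benzylated (NaH, BnBr) to give the benzyl ether F4.
   - DDQ removes the 4-methoxybenzyl group to give the free benzylic alcohol F5.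
   - F5 is cyclised by intramolecular SNAr (t-BuOK, DMF, 90 °C) to 13.

2. Step 11. What may go wrong:
   - Capture of the C4 cation by the carbonyl-deactivated, benzylated ring D may be slow, so that 14 self-condenses.
   - Attack may occur through C6 instead of C8.

   Fallback: it sets out from 14 and unprotected taxifolin 15 and comes back at 18. The free phloroglucinol ring of 15 is far more nucleophilic. Coupling with Sc(OTf)3 in THF should give the half-protected dimer F6, penta-O-benzyl-epicatechin-(4β→8)-taxifolin. Any 4→6 isomer is removed by chromatography, and F6 is hydrogenolysed (H2, Pd(OH)2/C) to 18.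

3. Step 2. What may go wrong:
   - Formylation at the position between the two benzyloxy groups (para to fluorine) may compete and give the regioisomeric aldehyde.

   Fallback: it sets out from 2 and comes back at 3. Directed ortho-metalation replaces electrophilic substitution: n-BuLi, THF, −78 °C should deprotonate the most acidic position, flanked by fluorine and benzyloxy, to give the aryllithium F7. This is kept cold to avoid benzyne formation and quenched with DMF to give 3.

**Further compounds**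
F1 | step 8 | 4-[(1R)-2,2-bis(benzyloxy)-1-(4-methoxybenzyloxy)ethyl]-1,2-bis(benzyloxy)benzene | COc1ccc(CO[C@H](c2ccc(OCc3ccccc3)c(OCc3ccccc3)c2)C(OCc2ccccc2)OCc2ccccc2)cc1
F2 | step 8 | (2R)-2-[3,4-bis(benzyloxy)phenyl]-2-(4-methoxybenzyloxy)acetaldehyde | COc1ccc(CO[C@H](c2ccc(OCc3ccccc3)c(OCc3ccccc3)c2)C=O)cc1
F3 | step 8 | (1R,2R)-3-[2,4-bis(benzyloxy)-6-fluorophenyl]-1-[3,4-bis(benzyloxy)phenyl]-1-(4-methoxybenzyloxy)propan-2-ol | COc1ccc(CO[C@H](c2ccc(OCc3ccccc3)c(OCc3ccccc3)c2)[C@H](O)Cc2c(F)cc(OCc3ccccc3)cc2OCc2ccccc2)cc1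
F4 | step 8 | benzyl ether of F3 at O3 | COc1ccc(CO[C@H](c2ccc(OCc3ccccc3)c(OCc3ccccc3)c2)[C@H](OCc2ccccc2)Cc2c(F)cc(OCc3ccccc3)cc2OCc2ccccc2)cc1
F5 | step 8 | (1R,2R)-2-(benzyloxy)-3-[2,4-bis(benzyloxy)-6-fluorophenyl]-1-[3,4-bis(benzyloxy)phenyl]propan-1-ol | O[C@H](c1ccc(OCc2ccccc2)c(OCc2ccccc2)c1)[C@H](OCc1ccccc1)Cc1c(F)cc(OCc2ccccc2)cc1OCc1ccccc1
F6 | step 11 | 3,5,7,3',4'-penta-O-benzyl-(−)-epicatechin-(4β→8)-(+)-taxifolin | O=C1c2c(O)cc(O)c([C@H]3c4c(OCc5ccccc5)cc(OCc5ccccc5)cc4O[C@H](c4ccc(OCc5ccccc5)c(OCc5ccccc5)c4)[C@@H]3OCc3ccccc3)c2O[C@H](c2ccc(O)c(O)c2)[C@H]1O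
F7 | step 2 | [2,4-bis(benzyloxy)-6-fluorophenyl]lithium | [Li]c1c(F)cc(OCc2ccccc2)cc1OCc1ccccc1
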